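The target is ring B of an ent-labdane: a cyclohexene whose C7=C8 double bond lies opposite the C5–C10 fusion bond, with quaternary C10 (bearing C20 and C1) flanked by C9 and C5. This feature is cut by one intermolecular Diels–Alder disconnection (C5–C6 and C9–C10). A chiral oxazaborolidinium ion joins a geraniol-derived E-configured 1,2-disubstituted diene (C6–C9, C17, complete silyl-protected C11–C16 side chain) with ethyl (E)-3-formylcrotonate (C1, C10, C20, C5, C4). One operation gives ring B, the C7=C8 alkene and the stereocentres C5, C9 and C10. Ring A is then grown from the trans formyl and ester arms by two-carbon homologation, Claisen closure, two methyl additions and C3 hydroxylation.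

Key step: step 4

Assumption (numbering, configuration): labdane numbering is used. The SMILES reads as (3S,5S,9R,10S,13E), with C20 and C11 on one face of ring B, H5 and H9 on the other, and an equatorial 3-OH cis to C20.
Assumption (sense of induction): in the accepted model for α-substituted enals bound to the proline-derived oxazaborolidinium ion, the (S)-catalyst leaves the Re face of the α-carbon open. The target needs Si-face attack at C10, so the (R)-catalyst is used (both antipodes are commercial).

Step 1
Reactants: 1 geraniol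
Product: 2 geranyl tert-butyldiphenylsilyl ether
Conditions: t-BuPh2SiCl, imidazole, CH2Cl2, 0 °C to rt
Reagents that add atoms: tert-butyl(chloro)diphenylsilane CC(C)(C)[Si](Cl)(c1ccccc1)c1ccccc1
Why: Standard silylation of a primary allylic alcohol, the TBDPS group being chosen because its weakly basic oxygen and acid stability should survive the strongly acidic boron cation of step 4, the aqueous acid of steps 6 and 9 and all organometallic steps.

Step 2
Reactants: 2 geranyl tert-butyldiphenylsilyl ether
Product: 4 (2E,6E)-8-(tert-butyldiphenylsilyloxy)-2,6-dimethylocta-2,6-dienal, via allylic alcohol 3 (not isolated)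
Conditions: SeO2 (10 mol %), t-BuOOH, salicylic acid (10 mol %), CH2Cl2, 0 °C to rt; wash, dry; then MnO2, CH2Cl2, rt
Reagents that add atoms: tert-butyl hydroperoxide CC(C)(C)OO (terminal oxygen source); selenium dioxide O=[Se]=O (catalytic oxygen carrier)
Why: Riley-type allylic oxidation (ene reaction, then [2,3]-sigmatropic shift) attacks the more electron-rich terminal alkene at its E methyl group, and MnO2 then converges the alcohol/enal mixture typical of this oxidation on the enal without touching the silyl-protected allylic position.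

Step 3
Reactants: 4 (2E,6E)-8-(tert-butyldiphenylsilyloxy)-2,6-dimethylocta-2,6-dienal
Product: 5 tert-butyl{[(2E,6E)-3,7-dimethylnona-2,6,8-trien-1-yl]oxy}diphenylsilane
Conditions: Ph3PCH3Br, KOt-Bu, THF, 0 °C; then 4, 0 °C
Reagents that add atoms: methyltriphenylphosphonium bromide C[P+](c1ccccc1)(c1ccccc1)c1ccccc1.[Br-]
Why: Wittig methylenation of an enal with a non-stabilised ylide is fast at low temperature and leaves untouched the E geometry of the C8=C9 bond, which later defines C9.

Step 4
Reactants: 5 tert-butyl{[(2E,6E)-3,7-dimethylnona-2,6,8-trien-1-yl]oxy}diphenylsilane; 6 ethyl (2E)-3-methyl-4-oxobut-2-enoate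
Product: 7 ethyl (1S,5R,6S)-5-[(3E)-5-(tert-butyldiphenylsilyloxy)-3-methylpent-3-en-1-yl]-6-formyl-4,6-dimethylcyclohex-3-ene-1-carboxylate
Conditions: (R)-3,3-diphenyl-1-(2-methylphenyl)tetrahydro-1H,3H-pyrrolo[1,2-c][1,3,2]oxazaborole (20 mol %), (CF3SO2)2NH (17 mol %), 6 (2 equiv), CH2Cl2, −78 to −20 °C
Reagents that add atoms: none
Why: The cation formed from the oxazaborolidine and (CF3SO2)2NH binds the formyl oxygen of 6, lowers its LUMO and places the largest coefficient on C5, so that a concerted but asynchronous intermolecular [4+2] cycloaddition begins with C5–C6 bonding at the unsubstituted diene terminus and ends with C9–C10 bonding, the closest known reaction type being the oxazaborolidinium-catalysed enantioselective Diels–Alder reaction of α-substituted enals with acyclic dienes. Ring B is closed in this one six-electron event, both ring bonds forming suprafacially on each partner and the C7=C8 double bond arising from the two inner diene carbons. C5 and C10 are fixed relative to each other by the E geometry of 6 (C1 trans to C4 and C20 cis to C4), which is the later trans fusion of rings A and B. C9 is fixed by the E geometry of the C8=C9 bond together with a transition state that keeps the catalyst-laden formyl group exo, away from the C8 methyl group and C11, and the ester and C20 endo, so that C11 ends cis to C20. The absolute configuration comes from the (R)-catalyst, whose convex-face phenyl group covers the Re face of C10 and leaves the Si face to the diene. The step needs ortho regiochemistry against the para bias of the C8 methyl group and the pull of the ester, which is secured by selective complexation of the aldehyde and by the stronger directing effect of the terminal C9 alkyl group, while the weakly basic TBDPS ether and a slight excess of oxazaborolidine over acid protect the allylic C15–O bond.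

Step 5
Reactants: 8 ethyl vinyl ether; 9 triphenylphosphine hydrobromide
Product: 10 (1-ethoxyethyl)triphenylphosphonium bromide (racemic)
Conditions: CH2Cl2, 0 °C to rt; precipitation with Et2O
Reagents that add atoms: none
Why: Protonation of the enol ether gives an oxocarbenium ion that PPh3 captures (Markovnikov addition, the known access to 1-alkoxyalkylphosphonium salts), and the racemic centre disappears on ylide formation.

Step 6
Reactants: 7 ring B aldehyde ester; 10 (1-ethoxyethyl)triphenylphosphonium bromide
Product: 13 ethyl (1S,5R,6S)-5-[(3E)-5-(tert-butyldiphenylsilyloxy)-3-methylpent-3-en-1-yl]-4,6-dimethyl-6-(2-oxopropyl)cyclohex-3-ene-1-carboxylate, via ethoxyethylidene ylide 11 (not isolated), via ethyl enol ether 12 (not isolated)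
Conditions: 10 (2 equiv), KN(SiMe3)2, THF, −78 to −40 °C; 7, −78 °C to rt; then 1 M HCl, THF, rt
Reagents that add atoms: water O
Why: Wittig olefination with an α-alkoxy ylide followed by enol ether hydrolysis is the two-carbon variant of the methoxymethylene homologation, in which the non-enolisable aldehyde reacts far faster than the hindered ester, the E/Z ratio of 12 is irrelevant, and dilute acid leaves the TBDPS ether, the alkenes and C5, C9 and C10 unchanged.

Step 7
Reactants: 13 keto ester
Product: 14 (5S,9R,10S,13E)-15-(tert-butyldiphenylsilyloxy)-18,19-dinorlabda-7,13-diene-2,4-dione (trans-fused)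
Conditions: KOt-Bu (2.5 equiv), THF, 0 °C to rt; 1 M HCl to pH 3
Reagents that add atoms: none
Why: In this intramolecular Claisen (Dieckmann-type) acylation only the C3 methyl enolate can reach the ester through a six-membered transition state (the C1 enolate would give a cyclobutanone), so ring A closes with one regiochemistry, unlike an aldol of the corresponding 2,4-diketone with its two competing six-ring modes, and the product rests as its stable enolate so that the trans-diequatorial arms become a trans fusion without loss of C5.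

Step 8
Reactants: 14 bicyclic 2,4-dione
Product: 15 (5S,9R,10S,13E)-15-(tert-butyldiphenylsilyloxy)-2-methoxy-18,19-dinorlabda-2,7,13-trien-4-one
Conditions: HC(OMe)3, MeOH, camphorsulfonic acid (5 mol %), rt
Reagents that add atoms: trimethyl orthoformate COC(OC)OC; methanol CO
Why: Acid-catalysed enol etherification of a cyclic 1,3-dione under equilibrating conditions places the methoxy group on the less hindered C2 and keeps the carbonyl at C4, where a methoxy group would clash with C6H2 and the branched C5, and any minor isomer can be hydrolysed back to 14.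

Step 9
Reactants: 15 vinylogous ester
Product: 17 (5R,9R,10S,13E)-15-(tert-butyldiphenylsilyloxy)-19-norlabda-3,7,13-trien-2-one, via tertiary carbinol 16 (not isolated)
Conditions: MeLi, Et2O–THF, −78 to 0 °C; then 1 M HCl, THF, rt
Reagents that add atoms: methyllithium [Li]C; water O
Why: In this Stork–Danheiser transposition, 1,2-addition of MeLi to the C4 carbonyl and acid-induced loss of water and methanol give C2=O and C3=C4(CH3) regiospecifically, the transient C4 carbinol centre being destroyed and the short mild acid treatment leaving the γ-position C5 untouched.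

Step 10
Reactants: 17 enone
Product: 18 (5R,9R,10S,13E)-15-(tert-butyldiphenylsilyloxy)-2-(trimethylsilyloxy)labda-2,7,13-triene
Conditions: Me2CuLi (from CuI and MeLi), Me3SiCl, Et2O–THF, −78 to −20 °C; Et3N, cold aq NaHCO3
Reagents that add atoms: methyllithium [Li]C (as Me2CuLi); chlorotrimethylsilane C[Si](C)(C)Cl
Why: The Me3SiCl-accelerated Gilman conjugate addition, established on isophorone-type β,β-disubstituted enones that carry a syn-axial methyl group, builds the non-stereogenic C4 gem-dimethyl centre and stores the regiochemistry as the C2=C3 silyl enol ether, after which C5 can no longer epimerise.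

Step 11
Reactants: 18 silyl enol ether
Product: 20 (3R,5S,9R,10S,13E)-15-(tert-butyldiphenylsilyloxy)-3-hydroxylabda-7,13-dien-2-one (axial OH trans to C20), via lithium enolate 19 (not isolated)
Conditions: MeLi, THF, 0 °C; −78 °C, 3-phenyl-2-(phenylsulfonyl)oxaziridine; AcOH
Reagents that add atoms: 3-phenyl-2-(phenylsulfonyl)oxaziridine O=S(=O)(c1ccccc1)N1OC1c1ccccc1; methyllithium [Li]C (lithium of 19 only)
Why: MeLi cleavage of the silyl enol ether releases the C2=C3 lithium enolate regiospecifically, and the Davis oxidation, which unlike a peracid leaves the C7=C8 and C13=C14 alkenes alone, delivers oxygen to C3 from the face opposite C20 and the axial C4 methyl group, so the axial (3R) alcohol is expected as the main kinetic product.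

Step 12
Reactants: 20 axial ketol
Product: 21 (3S,5S,9R,10S,13E)-15-(tert-butyldiphenylsilyloxy)-3-hydroxylabda-7,13-dien-2-one (equatorial OH cis to C20)
Conditions: NaOMe (20 mol %), degassed MeOH, Ar, rt
Reagents that add atoms: none
Why: Base-catalysed ketol equilibration through the enediolate with exclusion of air should funnel the material to the (3S) isomer, because the equatorial hydroxyl is hydrogen-bonded to the carbonyl and free of syn-axial contacts and because a C2 carbonyl, unlike a C3 carbonyl, removes the axial hydrogen that is syn-axial to both C20 and the axial C4 methyl group.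

Step 13
Reactants: 21 equatorial ketol
Product: 22 (3S,5S,9R,10S,13E)-3,15-dihydroxylabda-7,13-dien-2-one
Conditions: HF·pyridine, pyridine, THF, 0 °C to rt
Reagents that add atoms: none
Why: Fluoride-induced Si–O cleavage in a buffered acidic medium removes the TBDPS group without the basic conditions that could shift the ketol or promote its autoxidation.

Step 14
Reactants: 22 diol
Product: 23 (3S,5S,9R,10S,13E)-3-hydroxy-2-oxolabda-7,13-dien-15-yl acetate (target)
Conditions: Ac2O (1.1 equiv), pyridine, CH2Cl2, 0 °C
Reagents that add atoms: acetic anhydride CC(=O)OC(C)=O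
Why: In this selective acylation the unhindered primary allylic alcohol reacts much faster than the neopentyl, hydrogen-bonded C3 hydroxyl, so one equivalent of anhydride at low temperature without an acyl-transfer catalyst should give the monoacetate.

Compound list
1 | geraniol | CC(C)=CCC/C(C)=C/CO | starting material
2 | geranyl tert-butyldiphenylsilyl ether | CC(C)=CCC/C(C)=C/CO[Si](c1ccccc1)(c1ccccc1)C(C)(C)C | intermediate
3 | (2E,6E)-8-(tert-butyldiphenylsilyloxy)-2,6-dimethylocta-2,6-dien-1-ol | OC/C(C)=C/CC/C(C)=C/CO[Si](c1ccccc1)(c1ccccc1)C(C)(C)C | intermediate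
4 | (2E,6E)-8-(tert-butyldiphenylsilyloxy)-2,6-dimethylocta-2,6-dienal | O=C/C(C)=C/CC/C(C)=C/CO[Si](c1ccccc1)(c1ccccc1)C(C)(C)C | intermediate
5 | tert-butyl{[(2E,6E)-3,7-dimethylnona-2,6,8-trien-1-yl]oxy}diphenylsilane | C=C/C(C)=C/CC/C(C)=C/CO[Si](c1ccccc1)(c1ccccc1)C(C)(C)C | intermediate
6 | ethyl (2E)-3-methyl-4-oxobut-2-enoate | CCOC(=O)/C=C(\C)C=O | starting material
7 | ethyl (1S,5R,6S)-5-[(3E)-5-(tert-butyldiphenylsilyloxy)-3-methylpent-3-en-1-yl]-6-formyl-4,6-dimethylcyclohex-3-ene-1-carboxylate | CC(C)(C)[Si](c1ccccc1)(c1ccccc1)OC/C=C(\C)CC[C@@H]1C(C)=CC[C@H](C(=O)OCC)[C@@]1(C)C=O | intermediate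
8 | ethyl vinyl ether | C=COCC | starting material
9 | triphenylphosphine hydrobromide | [Br-].[PH+](c1ccccc1)(c1ccccc1)c1ccccc1 | starting material
10 | (1-ethoxyethyl)triphenylphosphonium bromide (racemic) | CCOC(C)[P+](c1ccccc1)(c1ccccc1)c1ccccc1.[Br-] | intermediate
11 | (1-ethoxyethylidene)triphenylphosphorane | CCOC(C)=P(c1ccccc1)(c1ccccc1)c1ccccc1 | intermediate
12 | 6-(2-ethoxyprop-1-en-1-yl) analogue of 7 (E/Z mixture, ring stereocentres as in 7) | CC(C)(C)[Si](c1ccccc1)(c1ccccc1)OC/C=C(\C)CC[C@@H]1C(C)=CC[C@H](C(=O)OCC)[C@@]1(C)C=C(C)OCC | intermediate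
13 | ethyl (1S,5R,6S)-5-[(3E)-5-(tert-butyldiphenylsilyloxy)-3-methylpent-3-en-1-yl]-4,6-dimethyl-6-(2-oxopropyl)cyclohex-3-ene-1-carboxylate | CC(C)(C)[Si](c1ccccc1)(c1ccccc1)OC/C=C(\C)CC[C@@H]1C(C)=CC[C@H](C(=O)OCC)[C@@]1(C)CC(C)=O | intermediate
14 | (5S,9R,10S,13E)-15-(tert-butyldiphenylsilyloxy)-18,19-dinorlabda-7,13-diene-2,4-dione | CC(C)(C)[Si](c1ccccc1)(c1ccccc1)OC/C=C(\C)CC[C@@H]1C(C)=CC[C@@H]2C(=O)CC(=O)C[C@@]12C | intermediate
15 | (5S,9R,10S,13E)-15-(tert-butyldiphenylsilyloxy)-2-methoxy-18,19-dinorlabda-2,7,13-trien-4-one | CC(C)(C)[Si](c1ccccc1)(c1ccccc1)OC/C=C(\C)CC[C@@H]1C(C)=CC[C@@H]2C(=O)C=C(OC)C[C@@]12C | intermediate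
16 | 15-(tert-butyldiphenylsilyloxy)-2-methoxy-19-norlabda-2,7,13E-trien-4-ol (C4 epimers, other centres as in 15) | CC(C)(C)[Si](c1ccccc1)(c1ccccc1)OC/C=C(\C)CC[C@@H]1C(C)=CC[C@@H]2C(C)(O)C=C(OC)C[C@@]12C | intermediate
17 | (5R,9R,10S,13E)-15-(tert-butyldiphenylsilyloxy)-19-norlabda-3,7,13-trien-2-one | CC(C)(C)[Si](c1ccccc1)(c1ccccc1)OC/C=C(\C)CC[C@@H]1C(C)=CC[C@@H]2C(C)=CC(=O)C[C@@]12C | intermediate
18 | (5R,9R,10S,13E)-15-(tert-butyldiphenylsilyloxy)-2-(trimethylsilyloxy)labda-2,7,13-triene | CC(C)(C)[Si](c1ccccc1)(c1ccccc1)OC/C=C(\C)CC[C@@H]1C(C)=CC[C@@H]2C(C)(C)C=C(O[Si](C)(C)C)C[C@@]12C | intermediate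
19 | lithium C2=C3 enolate derived from 18 | CC(C)(C)[Si](c1ccccc1)(c1ccccc1)OC/C=C(\C)CC[C@@H]1C(C)=CC[C@@H]2C(C)(C)C=C([O-])C[C@@]12C.[Li+] | intermediate
20 | (3R,5S,9R,10S,13E)-15-(tert-butyldiphenylsilyloxy)-3-hydroxylabda-7,13-dien-2-one | CC(C)(C)[Si](c1ccccc1)(c1ccccc1)OC/C=C(\C)CC[C@@H]1C(C)=CC[C@@H]2C(C)(C)[C@@H](O)C(=O)C[C@@]12C | intermediate
21 | (3S,5S,9R,10S,13E)-15-(tert-butyldiphenylsilyloxy)-3-hydroxylabda-7,13-dien-2-one | CC(C)(C)[Si](c1ccccc1)(c1ccccc1)OC/C=C(\C)CC[C@@H]1C(C)=CC[C@@H]2C(C)(C)[C@H](O)C(=O)C[C@@]12C | intermediate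
22 | (3S,5S,9R,10S,13E)-3,15-dihydroxylabda-7,13-dien-2-one | OC/C=C(\C)CC[C@@H]1C(C)=CC[C@@H]2C(C)(C)[C@H](O)C(=O)C[C@@]12C | intermediate
23 | (3S,5S,9R,10S,13E)-3-hydroxy-2-oxolabda-7,13-dien-15-yl acetate | CC(=O)OC/C=C(\C)CC[C@@H]1C(C)=CC[C@@H]2C(C)(C)[C@H](O)C(=O)C[C@@]12C | target

Total step count: 14 (13 in the main line plus the preparation of salt 10).
Longest linear sequence: 13 steps, from geraniol 1 (steps 1–4 and 6–14).

Steps most likely to fail

**Step 4.** The cycloaddition may stall at the congested C9–C10 bond. It may also leak into the regioisomer in which C9 bonds to C5, or lose exo/endo and facial control.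
- The fallback sets out from 4 and comes back at 7. It changes the diene class so that the substituent effects reinforce each other.
- MeMgBr adds to enal 4 to give the secondary allylic alcohol F1, and MnO2 gives the methyl enone F2.
- t-BuMe2SiOSO2CF3 with Et3N gives the cross-conjugated 2-silyloxy diene F3. Its C7 oxygen makes C6 clearly the most nucleophilic terminus, and it belongs to the diene class that responds best to the same boron cation.
- Cycloaddition with 6 gives the silyl enol ether adduct F4.
- CsF and PhN(SO2CF3)2 convert F4 into the enol triflate F5.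
- Palladium-catalysed formate reduction (Pd(OAc)2, PPh3, HCO2H, n-Bu3N) removes the C7 oxygen and returns 7.

**Step 6.** The fully substituted ylide may decompose before it reaches the neopentyl formyl group, so the olefination stays incomplete.
- The fallback sets out from 7 and comes back at 13. It builds the two carbons one at a time with smaller reagents.
- The ylide from (methoxymethyl)triphenylphosphonium chloride and KOt-Bu gives the methyl enol ether F6, and dilute HCl gives the homologous aldehyde F7.
- MeMgBr at −78 °C, where the aldehyde reacts far faster than the hindered ester, gives the secondary alcohol F8.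
- Dess–Martin periodinane oxidises F8 to 13.

**Step 12.** The equilibration may stop at a mixture of C3 epimers, drift towards the 2-hydroxy-3-ketone, or be overtaken by autoxidation.
- The fallback sets out from 20 (or a mixture of 20 and 21) and comes back at 22. It sets C3 kinetically by hydride delivery instead of by thermodynamics.
- Dess–Martin oxidation gives the 2,3-dione, which rests as the diosphenol F9, and t-BuMe2SiCl with imidazole gives its silyl ether F10.
- Luche reduction (NaBH4, CeCl3·7H2O, MeOH) delivers hydride to C3 from the face opposite C20 and the axial C4 methyl group. This gives the allylic alcohol F11 with the hydroxyl cis to C20.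
- HF·pyridine then cleaves both silyl groups, the liberated enol tautomerises to the C2 ketone, and 22 results.

Further compounds
F1 | step 4 | (3E,7E)-9-(tert-butyldiphenylsilyloxy)-3,7-dimethylnona-3,7-dien-2-ol (racemic) | CC(O)/C(C)=C/CC/C(C)=C/CO[Si](c1ccccc1)(c1ccccc1)C(C)(C)C
F2 | step 4 | (3E,7E)-9-(tert-butyldiphenylsilyloxy)-3,7-dimethylnona-3,7-dien-2-one | CC(=O)/C(C)=C/CC/C(C)=C/CO[Si](c1ccccc1)(c1ccccc1)C(C)(C)C
F3 | step 4 | (3E,7E)-2-(tert-butyldimethylsilyloxy)-9-(tert-butyldiphenylsilyloxy)-3,7-dimethylnona-1,3,7-triene | C=C(O[Si](C)(C)C(C)(C)C)/C(C)=C/CC/C(C)=C/CO[Si](c1ccccc1)(c1ccccc1)C(C)(C)C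
F4 | step 4 | 3-(tert-butyldimethylsilyloxy) analogue of 7 (C7 silyl enol ether, stereocentres as in 7) | CC(C)(C)[Si](c1ccccc1)(c1ccccc1)OC/C=C(\C)CC[C@@H]1C(C)=C(O[Si](C)(C)C(C)(C)C)C[C@H](C(=O)OCC)[C@@]1(C)C=O
F5 | step 4 | 3-(trifluoromethylsulfonyloxy) analogue of 7 (C7 enol triflate, stereocentres as in 7) | CC(C)(C)[Si](c1ccccc1)(c1ccccc1)OC/C=C(\C)CC[C@@H]1C(C)=C(OS(=O)(=O)C(F)(F)F)C[C@H](C(=O)OCC)[C@@]1(C)C=O
F6 | step 6 | 6-(2-methoxyethenyl) analogue of 7 (E/Z mixture, stereocentres as in 7) | CC(C)(C)[Si](c1ccccc1)(c1ccccc1)OC/C=C(\C)CC[C@@H]1C(C)=CC[C@H](C(=O)OCC)[C@@]1(C)C=COC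
F7 | step 6 | 6-(2-oxoethyl) analogue of 7 (stereocentres as in 7) | CC(C)(C)[Si](c1ccccc1)(c1ccccc1)OC/C=C(\C)CC[C@@H]1C(C)=CC[C@H](C(=O)OCC)[C@@]1(C)CC=O
F8 | step 6 | 6-(2-hydroxypropyl) analogue of 7 (carbinol epimers, ring stereocentres as in 7) | CC(C)(C)[Si](c1ccccc1)(c1ccccc1)OC/C=C(\C)CC[C@@H]1C(C)=CC[C@H](C(=O)OCC)[C@@]1(C)CC(C)O
F9 | step 12 | 15-(tert-butyldiphenylsilyloxy)-2-hydroxylabda-1,7,13E-trien-3-one (diosphenol, C5, C9, C10 as in 21) | CC(C)(C)[Si](c1ccccc1)(c1ccccc1)OC/C=C(\C)CC[C@@H]1C(C)=CC[C@@H]2C(C)(C)C(=O)C(O)=C[C@@]12C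
F10 | step 12 | 2-(tert-butyldimethylsilyloxy)-15-(tert-butyldiphenylsilyloxy)labda-1,7,13E-trien-3-one | CC(C)(C)[Si](c1ccccc1)(c1ccccc1)OC/C=C(\C)CC[C@@H]1C(C)=CC[C@@H]2C(C)(C)C(=O)C(O[Si](C)(C)C(C)(C)C)=C[C@@]12C
F11 | step 12 | 2-(tert-butyldimethylsilyloxy)-15-(tert-butyldiphenylsilyloxy)labda-1,7,13E-trien-3-ol (OH cis to C20) | CC(C)(C)[Si](c1ccccc1)(c1ccccc1)OC/C=C(\C)CC[C@@H]1C(C)=CC[C@@H]2C(C)(C)[C@H](O)C(O[Si](C)(C)C(C)(C)C)=C[C@@]12C
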